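## Retrosynthetic overview

1. The coumestan is opened at the lactone C–O bond (closed last, by debenzylation and lactonisation) and at the furan ring. The furan comes from a β-keto ester and 4-(benzyloxy)-2-bromo-1-iodobenzene by Cu-catalysed C-arylation/O-arylation.
2. The β-keto ester comes from an 8-acetyl-2,2-dimethylchroman. Its dihydropyran ring is closed at C2–C3 by a Lewis-acid-catalysed [1,5]-hydride shift/cyclisation of an aryl isopropyl ether bearing an ortho alkylidene Meldrum's acid; the two carboxyl carbons on C3 are then excised.
3. Enabling feature: in the ring O1–C2(CH3)2–C3H2–C4H2–C4a–C8a, C2 is a tertiary carbon on the aryl ether oxygen and C4 a benzylic methylene on the neighbouring arene carbon. The methine H of an O-isopropyl group therefore sits 1,5 to C4 and can be handed over as hydride, which makes C4 a CH2 and C2 an oxocarbenium ion (stabilised by O1 and both methyl groups) in the same event.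
4. All A-ring substituents are placed from C2-symmetric 2',6'-dihydroxy-4'-methoxyacetophenone (mono-benzylation, OH-directed formylation, O-isopropylation).
5. Ring order: benzene A (bought) → dihydropyran (step 5) → furan with benzene D attached (step 10) → pyranone lactone (step 11).

Key step: step 5

Assumption: 3-bromo-4-iodophenol (12) is taken as a catalogue compound; the target has no stereocentre, and the single stereocentres of 9 and 14 are transient, so both are carried as racemates.

## Route

Step 1
Reactants: 1 2',6'-dihydroxy-4'-methoxyacetophenone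
Product: 2 1-[2-(benzyloxy)-6-hydroxy-4-methoxyphenyl]ethan-1-one
Conditions: BnBr (1.05 equiv), K2CO3, acetone, reflux
Reagents that add atoms: benzyl bromide, BrCc1ccccc1
Why: Williamson ether synthesis; the two hydroxyls of 1 are equivalent, and after the first O-benzylation the remaining one is locked in a hydrogen bond to the acetyl carbonyl, so clean mono-alkylation is expected.

Step 2
Reactants: 2 1-[2-(benzyloxy)-6-hydroxy-4-methoxyphenyl]ethan-1-one
Product: 3 3-acetyl-4-(benzyloxy)-2-hydroxy-6-methoxybenzaldehyde
Conditions: Cl2CHOMe, TiCl4, CH2Cl2, −40 → 0 °C; then 1 M HCl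
Reagents that add atoms: dichloromethyl methyl ether, COC(Cl)Cl; water, O
Why: Rieche formylation; the titanium phenoxide delivers the chloro(methoxy)methyl cation to the only free position ortho to the hydroxyl (also ortho to OMe and para to OBn), and aqueous work-up unmasks the aldehyde.

Step 3
Reactants: 3 3-acetyl-4-(benzyloxy)-2-hydroxy-6-methoxybenzaldehyde
Product: 4 3-acetyl-4-(benzyloxy)-6-methoxy-2-(propan-2-yloxy)benzaldehyde
Conditions: 2-iodopropane (3 equiv), K2CO3, DMF, 60 °C
Reagents that add atoms: 2-iodopropane, CC(C)I
Why: Williamson ether synthesis (SN2 with a secondary iodide in a dipolar aprotic solvent) on the only free phenol, which is flanked by two carbonyl groups and therefore readily deprotonated by carbonate; excess iodide compensates for E2 loss.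

Step 4
Reactants: 4 3-acetyl-4-(benzyloxy)-6-methoxy-2-(propan-2-yloxy)benzaldehyde
Product: 5 5-{[3-acetyl-4-(benzyloxy)-6-methoxy-2-(propan-2-yloxy)phenyl]methylidene}-2,2-dimethyl-1,3-dioxane-4,6-dione
Conditions: Meldrum's acid, pyrrolidine/AcOH (10 mol % each), toluene, 4 Å MS, rt
Reagents that add atoms: 2,2-dimethyl-1,3-dioxane-4,6-dione (Meldrum's acid), CC1(C)OC(=O)CC(=O)O1
Why: Knoevenagel condensation; the aldehyde, not the hindered aryl methyl ketone, condenses with the strongly C–H acidic Meldrum's acid at room temperature, where the hydride shift does not yet set in.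

Step 5
Reactants: 5 5-{[3-acetyl-4-(benzyloxy)-6-methoxy-2-(propan-2-yloxy)phenyl]methylidene}-2,2-dimethyl-1,3-dioxane-4,6-dione
Product: 7 8-acetyl-7-(benzyloxy)-5-methoxy-2,2,2',2'-tetramethylspiro[chromane-3,5'-[1,3]dioxane]-4',6'-dione, via oxocarbenium enolate zwitterion 6 (not isolated)
Conditions: Sc(OTf)3 (10 mol %), ClCH2CH2Cl, 4 Å MS, 60 °C
Reagents that add atoms: none
Why: Sc(OTf)3 chelates the two carbonyl groups of the alkylidene Meldrum's acid (whose aryl ring is twisted out of conjugation by its two ortho substituents), and the methine hydrogen of the O-isopropyl group is delivered as hydride to the benzylic carbon through a six-membered transition state ([1,5]-hydride transfer), which makes the future C4 a methylene and leaves zwitterion 6, an O-aryl isopropylidene oxocarbenium ion paired with a scandium-bound Meldrum's acid enolate. The enolate carbon (future C3) then adds to the oxocarbenium carbon (future C2) and closes the dihydropyran ring in a 6-(enolexo)-endo-trig Mannich-type collapse of the ion pair, so that the C2–C3 bond, the C4–H bond and the fully substituted O–C(CH3)2 centre arise in one redox-neutral operation. The closest known reaction type is the Lewis-acid-catalysed hydride-transfer cyclisation (internal-redox C(sp3)–H functionalisation, the oxygen counterpart of the tert-amino effect) of ortho-(2,2-diacylvinyl)aryl alkyl ethers to 3,3-diacylchromans. No stereocentre is created, because C2 carries two methyl groups and the spiro carbon C3 two equivalent acyl arms. The step needs hydride to come only from the isopropyl methine and to go only to the alkylidene carbon: the methoxy group would give a primary oxocarbenium ion, the benzyloxy group is para to the acceptor and out of reach, and the acetyl carbonyl is far less hydride-affine than the Sc-activated alkylidene Meldrum's acid. The acetyl group flanking the isopropoxy oxygen keeps the O–CH bond turned out of the ring plane toward the acceptor, and dry conditions keep 6 from being lost by hydrolysis.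

Step 6
Reactants: 7 8-acetyl-7-(benzyloxy)-5-methoxy-2,2,2',2'-tetramethylspiro[chromane-3,5'-[1,3]dioxane]-4',6'-dione
Product: 9 8-acetyl-7-(benzyloxy)-5-methoxy-2,2-dimethylchromane-3-carboxylic acid (racemic), via chromane-3,3-dicarboxylic acid 8 (not isolated)
Conditions: pyridine–H2O (10:1), 100 °C; then aq. HCl
Reagents that add atoms: water, O
Why: Hydrolytic opening of the cyclic acylal (loss of acetone) gives the gem-dicarboxylic acid, which undergoes thermal malonic acid decarboxylation through the usual six-membered transition state; the C3 stereocentre forms as a racemate and is erased in step 7.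

Step 7
Reactants: 9 8-acetyl-7-(benzyloxy)-5-methoxy-2,2-dimethylchromane-3-carboxylic acid (racemic)
Product: 10 1-[7-(benzyloxy)-5-methoxy-2,2-dimethylchroman-8-yl]ethan-1-one
Conditions: 9-mesityl-10-phenylacridinium BF4 (5 mol %), PhSSPh (10 mol %), i-Pr2NEt (20 mol %), CF3CH2OH, 450 nm LEDs, rt
Reagents that add atoms: none
Why: Photoredox hydrodecarboxylation; single-electron oxidation of the carboxylate by the excited acridinium, loss of CO2 and hydrogen-atom transfer from thiophenol (formed from the disulfide) to the secondary C3 radical leave the C3 methylene.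

Step 8
Reactants: 10 1-[7-(benzyloxy)-5-methoxy-2,2-dimethylchroman-8-yl]ethan-1-one
Product: 11 ethyl 3-[7-(benzyloxy)-5-methoxy-2,2-dimethylchroman-8-yl]-3-oxopropanoate
Conditions: NaH (2.5 equiv), (EtO)2CO, toluene, 90 °C; then aq. HCl
Reagents that add atoms: diethyl carbonate, CCOC(=O)OCC
Why: Crossed Claisen condensation of the methyl ketone enolate with diethyl carbonate, driven by irreversible deprotonation of the β-keto ester; both ortho oxygens are etherified, so no 4-hydroxycoumarin can form.

Step 9
Reactants: 12 3-bromo-4-iodophenol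
Product: 13 4-(benzyloxy)-2-bromo-1-iodobenzene
Conditions: BnBr, K2CO3, DMF, rt
Reagents that add atoms: benzyl bromide, BrCc1ccccc1
Why: Williamson ether synthesis on the free phenol; the benzyl ether matches the A-ring protecting group so that both fall in the last step.

Step 10
Reactants: 11 ethyl 3-[7-(benzyloxy)-5-methoxy-2,2-dimethylchroman-8-yl]-3-oxopropanoate; 13 4-(benzyloxy)-2-bromo-1-iodobenzene
Product: 15 ethyl 6-(benzyloxy)-2-[7-(benzyloxy)-5-methoxy-2,2-dimethylchroman-8-yl]-1-benzofuran-3-carboxylate, via C-arylated keto ester 14 (not isolated)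
Conditions: CuI (10 mol %), K2CO3 (2.5 equiv), THF, 100 °C (sealed tube)
Reagents that add atoms: none
Why: Copper-catalysed domino arylation of a β-keto ester with a 1-bromo-2-iodoarene: Hurtley-type C-arylation occurs at the more reactive C–I bond, and the enolate oxygen of 14 then closes the furan ring by intramolecular Ullmann O-arylation at C–Br, which places the benzyloxy group para to the new C–C bond as the target requires.

Step 11
Reactants: 15 ethyl 6-(benzyloxy)-2-[7-(benzyloxy)-5-methoxy-2,2-dimethylchroman-8-yl]-1-benzofuran-3-carboxylate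
Product: 17 target coumestan CNP0304440.0, via debenzylated hydroxy ester 16 (not isolated)
Conditions: H2 (1 atm), 10 % Pd/C, EtOAc–EtOH, rt; then p-TsOH (cat.), toluene, 80 °C
Reagents that add atoms: none
Why: Hydrogenolysis of both benzyl ethers frees the phenol next to the biaryl bond, which lactonises onto the neighbouring ethyl ester (acid-catalysed intramolecular transesterification, six-membered ring) to complete the coumestan; the tetrasubstituted furan double bond is not expected to be reduced under these conditions.

## Compound list

1 | 2',6'-dihydroxy-4'-methoxyacetophenone | CC(=O)c1c(O)cc(OC)cc1O | starting material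
2 | 1-[2-(benzyloxy)-6-hydroxy-4-methoxyphenyl]ethan-1-one | CC(=O)c1c(O)cc(OC)cc1OCc1ccccc1 | intermediate
3 | 3-acetyl-4-(benzyloxy)-2-hydroxy-6-methoxybenzaldehyde | CC(=O)c1c(OCc2ccccc2)cc(OC)c(C=O)c1O | intermediate
4 | 3-acetyl-4-(benzyloxy)-6-methoxy-2-(propan-2-yloxy)benzaldehyde | CC(=O)c1c(OCc2ccccc2)cc(OC)c(C=O)c1OC(C)C | intermediate
5 | 5-{[3-acetyl-4-(benzyloxy)-6-methoxy-2-(propan-2-yloxy)phenyl]methylidene}-2,2-dimethyl-1,3-dioxane-4,6-dione | CC(=O)c1c(OCc2ccccc2)cc(OC)c(C=C2C(=O)OC(C)(C)OC2=O)c1OC(C)C | intermediate
6 | oxocarbenium enolate zwitterion (O-aryl isopropylidene oxocarbenium ion with a benzylic CH2 and a Meldrum's acid enolate) | CC(=O)c1c(OCc2ccccc2)cc(OC)c(CC2=C([O-])OC(C)(C)OC2=O)c1[O+]=C(C)C | intermediate (not isolated)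
7 | 8-acetyl-7-(benzyloxy)-5-methoxy-2,2,2',2'-tetramethylspiro[chromane-3,5'-[1,3]dioxane]-4',6'-dione (no stereocentre) | CC(=O)c1c(OCc2ccccc2)cc(OC)c2CC3(C(=O)OC(C)(C)OC3=O)C(C)(C)Oc12 | intermediate
8 | 8-acetyl-7-(benzyloxy)-5-methoxy-2,2-dimethylchromane-3,3-dicarboxylic acid | CC(=O)c1c(OCc2ccccc2)cc(OC)c2CC(C(=O)O)(C(=O)O)C(C)(C)Oc12 | intermediate (not isolated)
9 | 8-acetyl-7-(benzyloxy)-5-methoxy-2,2-dimethylchromane-3-carboxylic acid (racemic) | CC(=O)c1c(OCc2ccccc2)cc(OC)c2CC(C(=O)O)C(C)(C)Oc12 | intermediate
10 | 1-[7-(benzyloxy)-5-methoxy-2,2-dimethylchroman-8-yl]ethan-1-one | CC(=O)c1c(OCc2ccccc2)cc(OC)c2CCC(C)(C)Oc12 | intermediate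
11 | ethyl 3-[7-(benzyloxy)-5-methoxy-2,2-dimethylchroman-8-yl]-3-oxopropanoate | CCOC(=O)CC(=O)c1c(OCc2ccccc2)cc(OC)c2CCC(C)(C)Oc12 | intermediate
12 | 3-bromo-4-iodophenol | Oc1ccc(I)c(Br)c1 | starting material
13 | 4-(benzyloxy)-2-bromo-1-iodobenzene | Ic1ccc(OCc2ccccc2)cc1Br | intermediate
14 | ethyl 2-[4-(benzyloxy)-2-bromophenyl]-3-[7-(benzyloxy)-5-methoxy-2,2-dimethylchroman-8-yl]-3-oxopropanoate (racemic) | CCOC(=O)C(c1ccc(OCc2ccccc2)cc1Br)C(=O)c1c(OCc2ccccc2)cc(OC)c2CCC(C)(C)Oc12 | intermediate (not isolated)
15 | ethyl 6-(benzyloxy)-2-[7-(benzyloxy)-5-methoxy-2,2-dimethylchroman-8-yl]-1-benzofuran-3-carboxylate | CCOC(=O)c1c(-c2c(OCc3ccccc3)cc(OC)c3CCC(C)(C)Oc23)oc2cc(OCc3ccccc3)ccc12 | intermediate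
16 | ethyl 6-hydroxy-2-(7-hydroxy-5-methoxy-2,2-dimethylchroman-8-yl)-1-benzofuran-3-carboxylate | CCOC(=O)c1c(-c2c(O)cc(OC)c3CCC(C)(C)Oc23)oc2cc(O)ccc12 | intermediate (not isolated)
17 | CNP0304440.0: 9-hydroxy-3-methoxycoumestan with a 2,2-dimethyl-3,4-dihydro-2H-pyran ring fused through O at C1 and CH2 at C2 (achiral) | COc1cc2oc(=O)c3c4ccc(O)cc4oc3c2c2c1CCC(C)(C)O2 | target

## Step count and risks

Total step count: 11. Longest linear sequence: 10 (steps 1–8, 10, 11).

Steps most likely to fail:

**Step 5.** The hydride transfer may be too slow, because the three alkoxy donors lower the hydride affinity of the alkylidene carbon. Alternatively, the oxocarbenium ion of 6 may be lost by proton loss and hydrolysis (O-dealkylation to the phenol) before the bond between the two fully substituted carbons closes. The fallback sets out from 2 and comes back at 10, and builds the dihydropyran ring by the aryl propargyl ether route instead. O-Alkylation of 2 with 3-chloro-3-methylbut-1-yne (K2CO3, KI, cat. CuI, DMF, 60 °C) should give 1-[2-(benzyloxy)-4-methoxy-6-[(2-methylbut-3-yn-2-yl)oxy]phenyl]ethan-1-one F1. Heating this ether in N,N-diethylaniline at 180 °C (aromatic Claisen rearrangement to the only free ortho position, [1,5]-H shift and oxa-6π electrocyclisation) should give 1-[7-(benzyloxy)-5-methoxy-2,2-dimethyl-2H-chromen-8-yl]ethan-1-one F2. Hydrogenation of its C3=C4 bond with H2 and RhCl(PPh3)3 in benzene–ethanol, which spares the benzyl ether, leads to 10.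

**Step 7.** The excited acridinium may oxidise the electron-rich trialkoxyarene instead of the carboxylate. The C3 radical may also open the dihydropyran ring by β-scission (expulsion of the aryloxyl radical) before hydrogen-atom transfer, since the thiol is present only in catalytic amount. The fallback sets out from 9 and comes back at 10, and is a Barton reductive decarboxylation, a radical chain without photooxidant and with a large excess of a fast hydrogen donor. Coupling of 9 with 1-hydroxypyridine-2(1H)-thione (DCC, cat. DMAP, CH2Cl2, dark) should give 2-thioxopyridin-1(2H)-yl 8-acetyl-7-(benzyloxy)-5-methoxy-2,2-dimethylchromane-3-carboxylate F3. Irradiation of this ester with a tungsten lamp in benzene containing excess 2-methylpropane-2-thiol leads to 10.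

**Step 2.** TiCl4 may cleave the benzyl ether, which sits ortho to the acetyl group and can be activated by chelation, or some formylation may take place para to the phenol. The fallback sets out from 1 and comes back at 3, and reverses the order so that regiochemistry is settled by symmetry and no benzyl ether meets the Lewis acid. Rieche formylation of the symmetric diol 1 (Cl2CHOMe, TiCl4, CH2Cl2, 0 °C; then aq. HCl), whose two free ring positions are equivalent, should give 3-acetyl-2,4-dihydroxy-6-methoxybenzaldehyde F4. Benzylation of this diol with one equivalent of BnBr (K2CO3, acetone) is expected to take place at the less hindered hydroxyl, the one flanked by only one carbonyl group, and leads to 3.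

## Further compounds

F1 | step 5 | 1-[2-(benzyloxy)-4-methoxy-6-[(2-methylbut-3-yn-2-yl)oxy]phenyl]ethan-1-one | CC(=O)c1c(OCc2ccccc2)cc(OC)cc1OC(C)(C)C#C
F2 | step 5 | 1-[7-(benzyloxy)-5-methoxy-2,2-dimethyl-2H-chromen-8-yl]ethan-1-one | CC(=O)c1c(OCc2ccccc2)cc(OC)c2C=CC(C)(C)Oc12
F3 | step 7 | 2-thioxopyridin-1(2H)-yl 8-acetyl-7-(benzyloxy)-5-methoxy-2,2-dimethylchromane-3-carboxylate (racemic) | CC(=O)c1c(OCc2ccccc2)cc(OC)c2CC(C(=O)On3ccccc3=S)C(C)(C)Oc12
F4 | step 2 | 3-acetyl-2,4-dihydroxy-6-methoxybenzaldehyde | CC(=O)c1c(O)cc(OC)c(C=O)c1O
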